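**Plan**

Retrosynthesis: the pyrimidine C2–NH2 bond (SNAr) and the indole C3–pyrimidine C4 bond (Friedel–Crafts-type heteroarylation) are cut first, leaving 5,6-dibromoindole. Its two C–Br bonds are traced back to C–Si bonds and the indole to an N-tosylindoline.
The benzo ring is then cut at C4–C5, C6–C7 and C3a–C7a. The enabling feature is that the vicinal dibromide sits on C5/C6, flanked by the CH carbons C4 and C7, while C3a and C7a are bridged by C3–C2–N1. C5/C6 are therefore the two carbons of a symmetric disilylalkyne, C7a/C7 an N-ethynyl group, and C3a/C4 the alkyne of an N-butynyl group.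
Forward: sulfonamide, then ynamide diyne; one cobalt-catalysed [2+2+2] cyclotrimerization closes the five-membered nitrogen ring and the benzene ring together. Ipso-bromination, dehydrogenation to the indole and N-deprotection follow; the pyrimidine ring is brought in intact and aminated last.
Stereochemistry: the target is achiral and has no stereocentre, so none has to be set.

Key step: step 4

Assumption: in step 5 the silyl group at C5 (para to nitrogen) is taken to be exchanged first; should C6 react first, the isomeric monobromide converges on the same dibromide 10.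

**Route**

Step 1
Reactants: 1 but-3-yn-1-amine; 2 4-methylbenzenesulfonyl chloride
Product: 3 N-(but-3-yn-1-yl)-4-methylbenzenesulfonamide
Conditions: Et3N, DMAP (cat.), CH2Cl2, 0 °C to rt
Reagents that add atoms: 4-methylbenzenesulfonyl chloride (compound 2), Cc1ccc(S(Cl)(=O)=O)cc1
Why: N-sulfonylation of a primary amine under Schotten–Baumann-type conditions is reliable, and the terminal alkyne is a spectator.

Step 2
Reactants: 3 N-(but-3-yn-1-yl)-4-methylbenzenesulfonamide; 4 phenyl[(trimethylsilyl)ethynyl]iodonium trifluoromethanesulfonate
Product: 5 N-(but-3-yn-1-yl)-4-methyl-N-[(trimethylsilyl)ethynyl]benzenesulfonamide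
Conditions: KN(SiMe3)2 (KHMDS, 1.0 equiv), toluene, 0 °C; then 4, 0 °C to rt
Reagents that add atoms: phenyl[(trimethylsilyl)ethynyl]iodonium trifluoromethanesulfonate (compound 4), C[Si](C)(C)C#C[I+]c1ccccc1.[O-]S(=O)(=O)C(F)(F)F
Why: N-alkynylation of a sulfonamide with an alkynyl(phenyl)iodonium salt should work because one equivalent of base removes only the N–H (the alkyne C–H is far less acidic), the potassium sulfonamide adds to the silyl-bearing alkyne carbon, iodobenzene leaves from the ylide, and a 1,2-shift in the alkylidene carbene gives the silyl ynamide.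

Step 3
Reactants: 5 N-(but-3-yn-1-yl)-4-methyl-N-[(trimethylsilyl)ethynyl]benzenesulfonamide
Product: 6 N-(but-3-yn-1-yl)-N-ethynyl-4-methylbenzenesulfonamide
Conditions: K2CO3 (0.2 equiv), MeOH/THF, 0 °C
Reagents that add atoms: none
Why: Base-catalysed methanolysis of the alkynyl C–Si bond (protodesilylation) is fast at 0 °C and should leave the N-sulfonyl ynamide and the second alkyne untouched.

Step 4
Reactants: 6 N-(but-3-yn-1-yl)-N-ethynyl-4-methylbenzenesulfonamide; 7 bis(trimethylsilyl)acetylene
Product: 8 1-tosyl-5,6-bis(trimethylsilyl)indoline [1-(4-methylbenzenesulfonyl)-5,6-bis(trimethylsilyl)-2,3-dihydro-1H-indole]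
Conditions: CpCo(CO)2 (10 mol %), 7 as solvent (large excess), slow syringe-pump addition of 6, hν (visible lamp), reflux (ca. 135 °C), Ar
Reagents that add atoms: bis(trimethylsilyl)acetylene (compound 7), C[Si](C)(C)C#C[Si](C)(C)C
Why: Loss of CO from CpCo(CO)2 frees a CpCo fragment (monovalent cobalt) that binds both alkynes of 6 and couples them oxidatively to a bicyclic cobaltacyclopentadiene (trivalent cobalt). This coupling forms C3a–C7a, so the five-membered nitrogen ring closes by intramolecular alkyne–alkyne coupling across the N1–C2–C3 tether. Alkyne 7 then inserts into a Co–C bond (or adds in a [4+2] sense) and reductive elimination forms C4–C5 and C6–C7, closing the benzene ring and releasing the CpCo fragment. The closest known reactions are the cobalt-catalysed co-cyclotrimerization of α,ω-diynes with bis(trimethylsilyl)acetylene to 1,2-bis(silyl)arenes and the metal-catalysed [2+2+2] of ynamide diynes to indolines. No stereocentre is formed. The selectivity needed is cross- over self-cyclotrimerization: 7 is too hindered to trimerize with itself and serves as the solvent while 6 is kept dilute by slow addition; regiochemistry is no issue because 7 is symmetric.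

Step 5
Reactants: 8 1-tosyl-5,6-bis(trimethylsilyl)indoline
Product: 10 5,6-dibromo-1-tosylindoline, via 5-bromo-1-tosyl-6-(trimethylsilyl)indoline 9 (not isolated)
Conditions: Br2 (2.5 equiv), CH2Cl2, 0 °C to rt, dark; aq. Na2S2O3 work-up
Reagents that add atoms: bromine, BrBr
Why: Electrophilic ipso-bromodesilylation should place bromine only on C5 and C6 because attack at the silicon-bearing carbons gives β-silyl-stabilised arenium ions, the first exchange is helped by relief of strain between the ortho silyl groups, and the silicon leaves as Me3SiBr so that no acid is formed to cause protodesilylation.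

Step 6
Reactants: 10 5,6-dibromo-1-tosylindoline
Product: 11 5,6-dibromo-1-tosyl-1H-indole
Conditions: DDQ (2 equiv), chlorobenzene, reflux
Reagents that add atoms: none
Why: Quinone dehydrogenation (hydride abstraction from benzylic C3, then loss of the C2 proton) is the standard way from N-sulfonylindolines to N-sulfonylindoles, and the aryl bromides and the sulfonamide are inert to DDQ.

Step 7
Reactants: 11 5,6-dibromo-1-tosyl-1H-indole
Product: 12 5,6-dibromo-1H-indole
Conditions: KOH, MeOH/THF/H2O, 65 °C
Reagents that add atoms: none
Why: Alkaline solvolysis of an N-sulfonylindole is easy because the indolide anion is a good leaving group from sulfur, and these non-reductive conditions leave both C–Br bonds alone.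

Step 8
Reactants: 12 5,6-dibromo-1H-indole; 13 2,4-dichloropyrimidine
Product: 14 5,6-dibromo-3-(2-chloropyrimidin-4-yl)-1H-indole
Conditions: AlCl3 (1.3 equiv), 13 (1.2 equiv), ClCH2CH2Cl, 80 °C
Reagents that add atoms: 2,4-dichloropyrimidine (compound 13), Clc1ccnc(Cl)n1
Why: Lewis-acid-promoted Friedel–Crafts-type heteroarylation (addition–elimination on the AlCl3-activated pyrimidine) should occur at the nucleophilic indole C3 and at the more electrophilic pyrimidine C4, keeping the 2-chloride for the last step.

Step 9
Reactants: 14 5,6-dibromo-3-(2-chloropyrimidin-4-yl)-1H-indole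
Product: 15 meridianin F [4-(5,6-dibromo-1H-indol-3-yl)pyrimidin-2-amine]
Conditions: NH3 (7 M in MeOH)/1,4-dioxane, sealed tube, 110 °C
Reagents that add atoms: ammonia, N
Why: SNAr aminolysis of a 2-chloropyrimidine with ammonia under pressure is routine, and the unactivated aryl bromides on the benzo ring do not react without a metal catalyst.

**Compound list**

1 | but-3-yn-1-amine | C#CCCN | starting material
2 | 4-methylbenzenesulfonyl chloride | Cc1ccc(S(Cl)(=O)=O)cc1 | starting material
3 | N-(but-3-yn-1-yl)-4-methylbenzenesulfonamide | C#CCCNS(=O)(=O)c1ccc(C)cc1 | intermediate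
4 | phenyl[(trimethylsilyl)ethynyl]iodonium trifluoromethanesulfonate | C[Si](C)(C)C#C[I+]c1ccccc1.[O-]S(=O)(=O)C(F)(F)F | starting material
5 | N-(but-3-yn-1-yl)-4-methyl-N-[(trimethylsilyl)ethynyl]benzenesulfonamide | C#CCCN(C#C[Si](C)(C)C)S(=O)(=O)c1ccc(C)cc1 | intermediate
6 | N-(but-3-yn-1-yl)-N-ethynyl-4-methylbenzenesulfonamide | C#CCCN(C#C)S(=O)(=O)c1ccc(C)cc1 | intermediate
7 | bis(trimethylsilyl)acetylene | C[Si](C)(C)C#C[Si](C)(C)C | starting material
8 | 1-tosyl-5,6-bis(trimethylsilyl)indoline | Cc1ccc(cc1)S(=O)(=O)N1CCc2cc([Si](C)(C)C)c([Si](C)(C)C)cc21 | intermediate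
9 | 5-bromo-1-tosyl-6-(trimethylsilyl)indoline | Cc1ccc(cc1)S(=O)(=O)N1CCc2cc(Br)c([Si](C)(C)C)cc21 | intermediate
10 | 5,6-dibromo-1-tosylindoline | Cc1ccc(cc1)S(=O)(=O)N1CCc2cc(Br)c(Br)cc21 | intermediate
11 | 5,6-dibromo-1-tosyl-1H-indole | Cc1ccc(cc1)S(=O)(=O)n1ccc2cc(Br)c(Br)cc21 | intermediate
12 | 5,6-dibromo-1H-indole | Brc1cc2cc[nH]c2cc1Br | intermediate
13 | 2,4-dichloropyrimidine | Clc1ccnc(Cl)n1 | starting material
14 | 5,6-dibromo-3-(2-chloropyrimidin-4-yl)-1H-indole | Clc1nccc(-c2c[nH]c3cc(Br)c(Br)cc23)n1 | intermediate
15 | meridianin F, 4-(5,6-dibromo-1H-indol-3-yl)pyrimidin-2-amine | Nc1nccc(-c2c[nH]c3cc(Br)c(Br)cc23)n1 | target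

**Count**

Total steps: 9. Longest linear sequence: 9 steps (1 to 15).

**Steps most likely to fail**

Step 4. The hindered disilylalkyne may insert into the cobaltacycle too slowly, so that self-condensation of the diyne, formation of inert cobalt–cyclobutadiene complexes or thermal loss of the ynamide take over. The fallback sets out from 6 and changes the alkyne partner and the halogenation manifold. Cobalt-mediated co-cyclization of 6 with commercial 2,2'-(ethyne-1,2-diyl)bis(4,4,5,5-tetramethyl-1,3,2-dioxaborolane), using CpCo(CO)2 with irradiation in refluxing xylene or stoichiometric Co2(CO)8, should give 5,6-bis(4,4,5,5-tetramethyl-1,3,2-dioxaborolan-2-yl)-1-tosylindoline F1. This alkyne is flatter at the substituent atoms and more electron-poor, so it should bind and insert more readily. Copper-mediated bromodeboronation of both C–B bonds (CuBr2, MeOH/H2O, 80 °C) would then give dibromide 10, where the route is rejoined; step 5 is not needed.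

Step 6. Hydride abstraction from an indoline that carries an N-sulfonyl group and two bromines may be so slow that decomposition at the required temperature competes. The fallback sets out from 10 and reverses the order of deprotection and oxidation. Acidic cleavage of the N-aryl sulfonamide (CF3SO3H, ClCH2CH2Cl, 90 °C; non-reductive, so the C–Br bonds stay) should give 5,6-dibromoindoline F2. As a free, electron-richer indoline it should be dehydrogenated at room temperature by MnO2 in CH2Cl2, giving 5,6-dibromoindole 12, where the route is rejoined; compound 11 is bypassed.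

Step 8. The two ring bromines lower the nucleophilicity of C3, so conversion may stall, and attack at pyrimidine C2 or N-arylation may compete. The fallback sets out from 11 and builds the pyrimidine ring instead of attaching it. Friedel–Crafts acetylation at C3 (AcCl, AlCl3, CH2Cl2) should give 1-(5,6-dibromo-1-tosyl-1H-indol-3-yl)ethan-1-one F3. Condensation with N,N-dimethylformamide dimethyl acetal (DMF, 110 °C) should give the enaminone (E)-1-(5,6-dibromo-1-tosyl-1H-indol-3-yl)-3-(dimethylamino)prop-2-en-1-one F4. Cyclocondensation with guanidine hydrochloride and K2CO3 in refluxing 2-methoxyethanol then forms the 2-aminopyrimidine and cleaves the N-tosyl group in the same operation, arriving directly at target 15; steps 7 to 9 are not needed.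

**Further compounds**

F1 | step 4 | 5,6-bis(4,4,5,5-tetramethyl-1,3,2-dioxaborolan-2-yl)-1-tosylindoline | Cc1ccc(cc1)S(=O)(=O)N1CCc2cc(B3OC(C)(C)C(C)(C)O3)c(B3OC(C)(C)C(C)(C)O3)cc21
F2 | step 6 | 5,6-dibromoindoline | Brc1cc2CCNc2cc1Br
F3 | step 8 | 1-(5,6-dibromo-1-tosyl-1H-indol-3-yl)ethan-1-one | CC(=O)c1cn(S(=O)(=O)c2ccc(C)cc2)c2cc(Br)c(Br)cc12
F4 | step 8 | (E)-1-(5,6-dibromo-1-tosyl-1H-indol-3-yl)-3-(dimethylamino)prop-2-en-1-one | CN(C)/C=C/C(=O)c1cn(S(=O)(=O)c2ccc(C)cc2)c2cc(Br)c(Br)cc12
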